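Remark on the chemistry (locants and assumptions): side-chain carbons are numbered C1' (benzylic CH2) to C16'; C20' is the acetoxymethyl carbon on C3'; O7 and O9 are the ketal oxygens on C7' and C9'. Tributyl[(benzyloxy)methyl]stannane is taken as a purchased reagent. Metal alkoxides of hydroxyl groups and tetrahedral adducts that exist only until work-up carry no number.

## The problem

The target is a tetraprenylated methylhydroquinone whose chain carbons C4'–C9' are folded into a 2,8-dioxabicyclo[3.2.1]octane: an oxolane ring (C4'–C5'–C6'–C7'–O7) and a 1,3-dioxane ring (C4'–O9–C9'–C8'–C7'–O7) that share the ketal carbon C4' and the tertiary ether carbon C7'. Its five stereocentres form two groups that cannot influence each other: C2'/C3' (a secondary acetate beside a fully substituted carbinol that also carries CH2OAc and the ketal carbon) and C7'/C4'/C9' in the bicycle. Inside the bicycle C7' fixes C4' through the O7 bridge, but in an open chain C7' (methyl against CH2) gives no useful 1,3-induction to C9', and both C9' epimers of an open keto diol would ketalise, so ring closure alone cannot correct C9'. C3' has to be set next to C2' among three oxygenated carbons, and in unmasked form C3'(OH)–C4'(=O) is an α-ketol open to acyloin shift and retro-aldol loss of C20' or C2'. The hydroquinone is oxidised by air and most oxidants, two acetates must sit beside a free tertiary hydroxyl, and the allylic ether at C9' with the two trisubstituted alkenes of the tail rules out hydrogenolysis, osmylation, ozone and strong acid once the tail is present. The feature that the plan uses: C9' is the only stereocentre on the three-atom bridge O9–C9'–C8', it is bonded to the ring oxygen O9, and its alkenyl group is equatorial on the dioxane chair, on the face syn to O7 and anti to the two-carbon bridge C5'–C6'. A cation at C9' is therefore a ring oxocarbenium ion whose open face is the one the target needs, so the C9'–C10' bond can be made last, on a bicycle that holds no alkene.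

## Retrosynthesis

26 ⇒ 24 (through quinone 25). No skeletal bond is cut; the two phenols are traced to methyl ethers. Methyl ethers survive organomagnesium reagents, Pd/O2, H2 and BF3 and are removed by oxidation and mild reduction that leave acetates alone. The forward step must oxidise the arene faster than the alkenes and must not ionise the ketal.

24 ⇒ 16 + 23. The C9'–C10' bond is cut. Cutting C8'–C9' (allylation or aldol on geranial) or C9'–O9 (ketalisation) would leave C9' to a chiral reagent on an open chain. The C9'–C10' cut makes C9' the acetal carbon of acetate 16, whose two anomers converge on one oxocarbenium ion, and lets the E geometry come from a stereodefined alkenylboron reagent 23. The precursor 16 lacks nine carbons, both alkenes and the C9' stereocentre. The forward reaction must ionise at C9' and not at C4', be attacked from the O7 face and keep the alkene geometry.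

16 ⇒ 15 ⇒ 14 ⇒ 13. The three acetyl groups and the benzyl ether are removed, then the C9'–O9 bond is cut and C9' is taken back from aldehyde to the terminal carbon of a vinyl group. One acetylation thus installs both acetates of the target and arms C9'. Hemiketal 13 is monocyclic and has no C9' stereocentre. The forward oxidation must be anti-Markovnikov; the aldehyde is then captured by the C4' hemiketal hydroxyl on its own.

13 ⇒ 6 + 9 (through 10, 11, 12). The C3'–C4' bond is cut. A C4'–C5' cut would need the complete diol on an acid derivative, and a C2'–C3' aldol would have to set two centres with a tetrasubstituted enolate. The chosen cut gives α-hydroxy ketone 6, whose only stereocentre C2' is tied to the C3' carbonyl in a magnesium chelate, and the metallated enol ether 11, which is C4' at the ketone oxidation level with O7 and C7' attached. The addition must come from the face of C2'–H.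

9 ⇒ 8 ⇒ 7. The C6=C7 alkene of (R)-linalool 7 is the cut. C3 of linalool becomes C7', C4–C6 become C6', C5', C4', and the vinyl group becomes C8'/C9'. One commercial terpene thus supplies six chain carbons, the C7' methyl and the C7' stereocentre. The ozonolysis must spare the vinyl group.

6 ⇒ 5 ⇒ 4 ⇒ 1 + 2. C3'–C20' is cut to a Weinreb amide 5 and a hydroxymethyl anion equivalent, and aryl–C1' is cut to aryl bromide 1 and glycidate 2. The glycidate brings C2' from the chiral pool; epoxide opening must occur at CH2.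

23 ⇒ 20 ⇒ 18 ⇒ 17. The C10'–B and C11'–CH3 bonds are cut; syn-carboalumination of alkyne 18 sets the E alkene, and 18 comes from bromide 17 and acetylide.

## Roads not taken

Alternative 1: the most obvious cut, both ketal C–O bonds (C4'–O7, C4'–O9), leading to open keto diol A1 with the whole tail, closed by acid-catalysed ketalisation. C9' would have to be set on the chain, for example by reagent-controlled reduction of enone A2, because C7' gives no 1,3-induction and the ketalisation accepts either C9' epimer. The α-ketol A1, the allylic alcohol and both alkenes would be carried through every step, and the C20' protecting group would have to be removed in their presence. The chosen plan needs no chiral reagent for C9' and meets the tail only in the last two steps.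

Alternative 2: cut C9'–O9 with allylic transposition, leading to tertiary allylic alcohol A3 (C9'=C10', hydroxyl on C11'). The forward key step would be a Re2O7-catalysed 1,3-transposition with ketal trapping under thermodynamic control, which would funnel C9' to the equatorial isomer. The equilibration passes through the C11' perrhenate, where C10'=C11' geometry is lost, and methyl against CH2R on C11' gives little thermodynamic preference for E. The tertiary allylic cation can also be captured by the C14' alkene, and the α-ketol is exposed to the acid. The chosen plan fixes the geometry in reagent 23.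

Alternative 3: delete O9 from the dioxane ring, leading to 7-oxanorbornanone A5, which Baeyer–Villiger oxygen insertion with bridgehead migration would convert to lactone A6; reduction and acetylation would then reach an acetate of the type of 16. A5 would come from a Diels–Alder reaction of furyl carbinol A4 with a ketene equivalent. Regiochemistry between the two differently substituted furan termini and facial selectivity relative to C3' are not controlled, and the sequence is at least four steps longer than the linalool route, which delivers the same acetal with C7' fixed.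

Key step: step 13

## Steps

Step 1
Reactants: 1 1-bromo-2,5-dimethoxy-4-methylbenzene; 2 methyl (2R)-oxirane-2-carboxylate
Product: 4 methyl (2R)-3-(2,5-dimethoxy-4-methylphenyl)-2-hydroxypropanoate, via arylmagnesium bromide 3 (not isolated)
Conditions: Mg, THF, reflux; then CuI (10 mol %), 2, THF, −40 → −20 °C; H2O
Reagents that add atoms: none
Why: Copper-catalysed SN2 opening of the terminal epoxide by the aryl Grignard reagent at the CH2 carbon; the stereocentre of 2 is not touched, so 4 is (R).

Step 2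
Reactants: 4 methyl (2R)-3-(2,5-dimethoxy-4-methylphenyl)-2-hydroxypropanoate
Product: 5 (2R)-3-(2,5-dimethoxy-4-methylphenyl)-2-hydroxy-N-methoxy-N-methylpropanamide
Conditions: MeNH(OMe)·HCl, i-PrMgCl, THF, −20 → 0 °C; H2O
Reagents that add atoms: N,O-dimethylhydroxylamine hydrochloride, CNOC.Cl
Why: Aminolysis of the ester by the chloromagnesium amide (Weinreb amide formation); the alkoxide formed from the free hydroxyl protects C2'–H from enolisation.

Step 3
Reactants: 5 (2R)-3-(2,5-dimethoxy-4-methylphenyl)-2-hydroxy-N-methoxy-N-methylpropanamide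
Product: 6 (3R)-1-(benzyloxy)-4-(2,5-dimethoxy-4-methylphenyl)-3-hydroxybutan-2-one
Conditions: i-PrMgCl (1 equiv), THF, −78 °C; then BnOCH2Li [Bu3SnCH2OBn, n-BuLi, THF, −78 °C]; H2O; used at once
Reagents that add atoms: tributyl[(benzyloxy)methyl]stannane, CCCC[Sn](CCCC)(CCCC)COCc1ccccc1
Why: Tin–lithium exchange gives the α-alkoxymethyllithium, which adds once to the Weinreb amide through the stable chelated tetrahedral adduct; the C2' alkoxide formed first keeps the stereocentre from deprotonation.

Step 4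
Reactants: 7 (3R)-3,7-dimethylocta-1,6-dien-3-ol ((R)-linalool)
Product: 8 (5R)-5-ethenyl-5-methyloxolan-2-ol (both anomers)
Conditions: O3 (1 equiv, Sudan Red 7B end point), CH2Cl2/MeOH, −78 °C; then Me2S
Reagents that add atoms: ozone, [O-][O+]=O
Why: Chemoselective ozonolysis: the electron-rich trisubstituted alkene reacts much faster than the vinyl group next to the allylic oxygen; the aldehyde closes onto the tertiary hydroxyl as the lactol, C7' untouched.

Step 5
Reactants: 8 (5R)-5-ethenyl-5-methyloxolan-2-ol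
Product: 9 (2R)-2-ethenyl-2-methyl-2,3-dihydrofuran
Conditions: MsCl, Et3N, CH2Cl2, −20 °C → reflux; distilled
Reagents that add atoms: none
Why: Anomeric sulfonate/chloride formation and elimination, the lactol dehydration used for furanoid glycals; no stereocentre is involved.

Step 6
Reactants: 9 (2R)-2-ethenyl-2-methyl-2,3-dihydrofuran; 6 (3R)-1-(benzyloxy)-4-(2,5-dimethoxy-4-methylphenyl)-3-hydroxybutan-2-one
Product: 13 2-[(2S,3R)-1-(benzyloxy)-4-(2,5-dimethoxy-4-methylphenyl)-2,3-dihydroxybutan-2-yl]-5-ethenyl-5-methyloxolan-2-ol (5R; both C2 epimers), via lithiated dihydrofuran 10 (not isolated), via dihydrofuranylmagnesium bromide 11 (not isolated), via enol ether diol 12 (not isolated)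
Conditions: 9, t-BuLi, THF, −78 → 0 °C; MgBr2·OEt2, −78 °C; add to 6 pre-treated with i-PrMgCl (1 equiv), THF, −78 → −20 °C; then AcOH/H2O/THF, 0 °C → rt
Reagents that add atoms: water, O
Why: The α-metallated cyclic enol ether is an acyl anion equivalent of C4' and adds to the magnesium alkoxide chelate of 6 (five-membered O–Mg–O ring, Cram cyclic model) from the face of C2'–H, which sets C3' as (S). Extra coordination of the C20' benzyloxy oxygen does not change the face because C20' is not stereogenic. Mild aqueous acid hydrates the enol ether 12 to hemiketal 13.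

Step 7
Reactants: 13 2-[(2S,3R)-1-(benzyloxy)-4-(2,5-dimethoxy-4-methylphenyl)-2,3-dihydroxybutan-2-yl]-5-ethenyl-5-methyloxolan-2-ol
Product: 14 (1S,5R)-1-[(2S,3R)-1-(benzyloxy)-4-(2,5-dimethoxy-4-methylphenyl)-2,3-dihydroxybutan-2-yl]-5-methyl-2,8-dioxabicyclo[3.2.1]octan-3-ol (both C3 epimers)
Conditions: PdCl2(PhCN)2 (10 mol %), CuCl2·2H2O (10 mol %), AgNO2 (5 mol %), t-BuOH/MeNO2 15:1, O2 (1 atm), rt
Reagents that add atoms: dioxygen, O=O
Why: Nitrite-modified, aldehyde-selective Wacker oxidation; the quaternary, oxygen-bearing C7' next to the vinyl group disfavours Markovnikov attack. The C9' aldehyde is trapped by the C4' hemiketal hydroxyl (6-exo-trig lactol closure), and the C4' configuration follows from C7' because O7 can bridge one face only.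

Step 8
Reactants: 14 (1S,5R)-1-[(2S,3R)-1-(benzyloxy)-4-(2,5-dimethoxy-4-methylphenyl)-2,3-dihydroxybutan-2-yl]-5-methyl-2,8-dioxabicyclo[3.2.1]octan-3-ol
Product: 15 (1S,5R)-1-[(2S,3R)-4-(2,5-dimethoxy-4-methylphenyl)-1,2,3-trihydroxybutan-2-yl]-5-methyl-2,8-dioxabicyclo[3.2.1]octan-3-ol
Conditions: H2 (1 atm), 10 % Pd/C, EtOAc/EtOH, rt
Reagents that add atoms: none
Why: Hydrogenolysis of the benzyl ether while no alkene is present; aryl methyl ethers, ketal and lactol are inert.

Step 9
Reactants: 15 (1S,5R)-1-[(2S,3R)-4-(2,5-dimethoxy-4-methylphenyl)-1,2,3-trihydroxybutan-2-yl]-5-methyl-2,8-dioxabicyclo[3.2.1]octan-3-ol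
Product: 16 (1S,5R)-1-[(2S,3R)-1,3-diacetoxy-4-(2,5-dimethoxy-4-methylphenyl)-2-hydroxybutan-2-yl]-5-methyl-2,8-dioxabicyclo[3.2.1]octan-3-yl acetate (both C3 epimers)
Conditions: Ac2O, pyridine, DMAP (cat.), CH2Cl2, 0 °C → rt
Reagents that add atoms: acetic anhydride, CC(=O)OC(C)=O
Why: Acylation of the primary, the secondary and the lactol hydroxyl; the tertiary C3' hydroxyl beside the ketal carbon is too hindered to react, so both acetates of the target and the leaving group at C9' are installed together.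

Step 10
Reactants: 17 5-bromo-2-methylpent-2-ene
Product: 18 6-methylhept-5-en-1-yne
Conditions: LiC≡CH·H2NCH2CH2NH2, DMSO, 10 °C → rt
Reagents that add atoms: lithium acetylide–ethylenediamine complex, [Li]C#C.NCCN
Why: SN2 alkylation of lithium acetylide by a primary homoallylic bromide.

Step 11
Reactants: 18 6-methylhept-5-en-1-yne
Product: 20 (1E)-1-iodo-2,6-dimethylhepta-1,5-diene, via alkenylalane 19 (not isolated)
Conditions: Me3Al, Cp2ZrCl2 (20 mol %), CH2Cl2, rt; then I2, THF, −30 °C; H2O
Reagents that add atoms: trimethylaluminium, C[Al](C)C; iodine, II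
Why: Zirconium-catalysed syn-carboalumination of the terminal alkyne (Negishi carboalumination) places methyl and aluminium cis, and iodinolysis proceeds with retention, which fixes the E geometry of the later C10'=C11' bond.

Step 12
Reactants: 20 (1E)-1-iodo-2,6-dimethylhepta-1,5-diene
Product: 23 potassium [(1E)-2,6-dimethylhepta-1,5-dien-1-yl]trifluoroborate, via alkenyllithium 21 (not isolated), via lithium alkenyltrimethoxyborate 22 (not isolated)
Conditions: t-BuLi (2 equiv), Et2O, −78 °C; B(OMe)3, −78 °C → rt; then aq. KHF2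
Reagents that add atoms: trimethyl borate, COB(OC)OC; potassium hydrogen difluoride, F.[F-].[K+]
Why: Iodine–lithium exchange with retention, borylation and fluoride exchange, the standard route to potassium alkenyltrifluoroborates.

Step 13
Reactants: 16 (1S,5R)-1-[(2S,3R)-1,3-diacetoxy-4-(2,5-dimethoxy-4-methylphenyl)-2-hydroxybutan-2-yl]-5-methyl-2,8-dioxabicyclo[3.2.1]octan-3-yl acetate; 23 potassium [(1E)-2,6-dimethylhepta-1,5-dien-1-yl]trifluoroborate
Product: 24 [(2S,3R)-3-acetoxy-4-(2,5-dimethoxy-4-methylphenyl)-2-{(1R,3S,5R)-3-[(1E)-2,6-dimethylhepta-1,5-dien-1-yl]-5-methyl-2,8-dioxabicyclo[3.2.1]octan-1-yl}-2-hydroxybutyl] acetate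
Conditions: BF3·OEt2 (3 equiv), 23 (2 equiv), MeCN/CH2Cl2, −40 → 0 °C; cold aqueous quench
Reagents that add atoms: none
Why: BF3 ionises the C9' acetate of either anomer to the same ring oxocarbenium ion O9=C9', and the alkenyldifluoroborane formed from 23 attacks it at the boron-bearing carbon; loss of boron from the β-borato tertiary cation restores the alkene with retention of the E geometry. The closest known reaction type is the BF3-promoted C-glycosylation of glycosyl acetates and fluorides, and the coupling of acetals, with potassium alkenyltrifluoroborates. No ring is closed; both rings are already in 16. The new stereocentre C9' is controlled by the bicycle: the two-carbon bridge C5'–C6' shields the axial face, so the nucleophile enters syn to O7, as nucleophiles do with bicyclo[3.2.1]octan-3-ones of the tropinone type, and the alkenyl group becomes equatorial, which is (S). The step needs ionisation at C9' and not at the ketal C4'; the acetate leaving group at C9' and the electron-poor C4', flanked by the oxygenated C3', secure this. The tertiary C3' hydroxyl cannot reach C9', because it is equatorial on C4' and 1,3-diequatorial to the reacting face. The aryl ring carries no free phenol and the molecule no other alkene, so no competing nucleophile is present.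

Step 14
Reactants: 24 [(2S,3R)-3-acetoxy-4-(2,5-dimethoxy-4-methylphenyl)-2-{(1R,3S,5R)-3-[(1E)-2,6-dimethylhepta-1,5-dien-1-yl]-5-methyl-2,8-dioxabicyclo[3.2.1]octan-1-yl}-2-hydroxybutyl] acetate
Product: 26 [(2S,3R)-3-acetoxy-4-(2,5-dihydroxy-4-methylphenyl)-2-{(1R,3S,5R)-3-[(1E)-2,6-dimethylhepta-1,5-dien-1-yl]-5-methyl-2,8-dioxabicyclo[3.2.1]octan-1-yl}-2-hydroxybutyl] acetate, via quinone 25 (not isolated)
Conditions: (NH4)2Ce(NO3)6 (2.2 equiv), MeCN/H2O, 0 °C; then Na2S2O4, EtOAc/H2O, rt, under N2
Reagents that add atoms: water, O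
Why: Oxidative demethylation of the 1,4-dimethoxyarene by tetravalent cerium (water adds at the two ipso carbons, methanol leaves) gives the quinone faster than the alkenes react; Na2S2O4 then reduces the quinone to the hydroquinone without touching acetates, ketal or alkenes.

## Compound list

1 | 1-bromo-2,5-dimethoxy-4-methylbenzene | COc1cc(C)c(OC)cc1Br | starting material
2 | methyl (2R)-oxirane-2-carboxylate | COC(=O)[C@H]1CO1 | starting material
3 | (2,5-dimethoxy-4-methylphenyl)magnesium bromide | COc1cc(C)c(OC)cc1[Mg]Br | intermediate (not isolated)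
4 | methyl (2R)-3-(2,5-dimethoxy-4-methylphenyl)-2-hydroxypropanoate | COC(=O)[C@@H](Cc1cc(OC)c(C)cc1OC)O | intermediate
5 | (2R)-3-(2,5-dimethoxy-4-methylphenyl)-2-hydroxy-N-methoxy-N-methylpropanamide | CON(C)C(=O)[C@@H](Cc1cc(OC)c(C)cc1OC)O | intermediate
6 | (3R)-1-(benzyloxy)-4-(2,5-dimethoxy-4-methylphenyl)-3-hydroxybutan-2-one | O=C(COCc1ccccc1)[C@@H](Cc1cc(OC)c(C)cc1OC)O | intermediate
7 | (3R)-3,7-dimethylocta-1,6-dien-3-ol, (R)-linalool | C=C[C@](C)(O)CCC=C(C)C | starting material
8 | (5R)-5-ethenyl-5-methyloxolan-2-ol, both anomers | C=C[C@@]1(C)CCC(O)O1 | intermediate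
9 | (2R)-2-ethenyl-2-methyl-2,3-dihydrofuran | C=C[C@@]1(C)CC=CO1 | intermediate
10 | [(5R)-5-ethenyl-5-methyl-4,5-dihydrofuran-2-yl]lithium | [Li]C1=CC[C@](C)(C=C)O1 | intermediate (not isolated)
11 | [(5R)-5-ethenyl-5-methyl-4,5-dihydrofuran-2-yl]magnesium bromide | Br[Mg]C1=CC[C@](C)(C=C)O1 | intermediate (not isolated)
12 | (2S,3R)-1-(benzyloxy)-4-(2,5-dimethoxy-4-methylphenyl)-2-[(5R)-5-ethenyl-5-methyl-4,5-dihydrofuran-2-yl]butane-2,3-diol | c1ccccc1COC[C@](O)([C@@H](Cc1cc(OC)c(C)cc1OC)O)C1=CC[C@](C)(C=C)O1 | intermediate (not isolated)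
13 | 2-[(2S,3R)-1-(benzyloxy)-4-(2,5-dimethoxy-4-methylphenyl)-2,3-dihydroxybutan-2-yl]-5-ethenyl-5-methyloxolan-2-ol, (5R), both C2 epimers | c1ccccc1COC[C@](O)([C@@H](Cc1cc(OC)c(C)cc1OC)O)C1(O)CC[C@](C)(C=C)O1 | intermediate
14 | (1S,5R)-1-[(2S,3R)-1-(benzyloxy)-4-(2,5-dimethoxy-4-methylphenyl)-2,3-dihydroxybutan-2-yl]-5-methyl-2,8-dioxabicyclo[3.2.1]octan-3-ol, both C3 epimers | c1ccccc1COC[C@](O)([C@@H](Cc1cc(OC)c(C)cc1OC)O)[C@]12CC[C@](C)(CC(O)O1)O2 | intermediate
15 | (1S,5R)-1-[(2S,3R)-4-(2,5-dimethoxy-4-methylphenyl)-1,2,3-trihydroxybutan-2-yl]-5-methyl-2,8-dioxabicyclo[3.2.1]octan-3-ol, both C3 epimers | OC[C@](O)([C@@H](Cc1cc(OC)c(C)cc1OC)O)[C@]12CC[C@](C)(CC(O)O1)O2 | intermediate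
16 | (1S,5R)-1-[(2S,3R)-1,3-diacetoxy-4-(2,5-dimethoxy-4-methylphenyl)-2-hydroxybutan-2-yl]-5-methyl-2,8-dioxabicyclo[3.2.1]octan-3-yl acetate, both C3 epimers | CC(=O)OC[C@](O)([C@@H](Cc1cc(OC)c(C)cc1OC)OC(C)=O)[C@]12CC[C@](C)(CC(OC(C)=O)O1)O2 | intermediate
17 | 5-bromo-2-methylpent-2-ene | CC(C)=CCCBr | starting material
18 | 6-methylhept-5-en-1-yne | C#CCCC=C(C)C | intermediate
19 | [(1E)-2,6-dimethylhepta-1,5-dien-1-yl]dimethylalumane | C[Al](C)/C=C(\C)CCC=C(C)C | intermediate (not isolated)
20 | (1E)-1-iodo-2,6-dimethylhepta-1,5-diene | I/C=C(\C)CCC=C(C)C | intermediate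
21 | [(1E)-2,6-dimethylhepta-1,5-dien-1-yl]lithium | [Li]/C=C(\C)CCC=C(C)C | intermediate (not isolated)
22 | lithium [(1E)-2,6-dimethylhepta-1,5-dien-1-yl]trimethoxyborate | [Li+].CO[B-](OC)(OC)/C=C(\C)CCC=C(C)C | intermediate (not isolated)
23 | potassium [(1E)-2,6-dimethylhepta-1,5-dien-1-yl]trifluoroborate | [K+].F[B-](F)(F)/C=C(\C)CCC=C(C)C | intermediate
24 | [(2S,3R)-3-acetoxy-4-(2,5-dimethoxy-4-methylphenyl)-2-{(1R,3S,5R)-3-[(1E)-2,6-dimethylhepta-1,5-dien-1-yl]-5-methyl-2,8-dioxabicyclo[3.2.1]octan-1-yl}-2-hydroxybutyl] acetate | CC(=O)OC[C@](O)([C@@H](Cc1cc(OC)c(C)cc1OC)OC(C)=O)[C@]12CC[C@](C)(C[C@@H](/C=C(\C)CCC=C(C)C)O1)O2 | intermediate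
25 | [(2S,3R)-3-acetoxy-2-{(1R,3S,5R)-3-[(1E)-2,6-dimethylhepta-1,5-dien-1-yl]-5-methyl-2,8-dioxabicyclo[3.2.1]octan-1-yl}-2-hydroxy-4-(4-methyl-3,6-dioxocyclohexa-1,4-dien-1-yl)butyl] acetate | CC(=O)OC[C@](O)([C@@H](CC1=CC(=O)C(C)=CC1=O)OC(C)=O)[C@]12CC[C@](C)(C[C@@H](/C=C(\C)CCC=C(C)C)O1)O2 | intermediate (not isolated)
26 | [(2S,3R)-3-acetoxy-4-(2,5-dihydroxy-4-methylphenyl)-2-{(1R,3S,5R)-3-[(1E)-2,6-dimethylhepta-1,5-dien-1-yl]-5-methyl-2,8-dioxabicyclo[3.2.1]octan-1-yl}-2-hydroxybutyl] acetate | CC(=O)OC[C@](O)([C@@H](Cc1cc(O)c(C)cc1O)OC(C)=O)[C@]12CC[C@](C)(C[C@@H](/C=C(\C)CCC=C(C)C)O1)O2 | target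

## Step count and least certain steps

Total step count: 14. Longest linear sequence: 9 steps (1, 2, 3, 6, 7, 8, 9, 13, 14).

Step 13 (key step). What may go wrong: attack from the axial face (poor facial selectivity), competing ionisation of the ketal at C4', re-ionisation of the allylic C9'–O9 bond of the product with loss of E geometry or elimination, and protodeboronation of the reagent before it couples. The fallback sets C9' by a chiral reagent on the open chain and closes the dioxane ring last. It sets out from 15 and returns at 24. Nozaki–Hiyama–Kishi coupling of the lactol (open aldehyde form) with iodide 20 (CrCl2, NiCl2 cat., DMF) should give the epimeric allylic alcohols 2-[(2S,3R)-4-(2,5-dimethoxy-4-methylphenyl)-1,2,3-trihydroxybutan-2-yl]-5-[(3E)-2-hydroxy-4,8-dimethylnona-3,7-dien-1-yl]-5-methyloxolan-2-ol F1. MnO2 should oxidise only the allylic carbinol to the enone F2. Reduction with (R)-2-methyl-CBS-oxazaborolidine and BH3·SMe2 should give the (9'S)-allylic alcohol F3. PPTS in CH2Cl2 should close the ketal to the triol (2S,3R)-4-(2,5-dimethoxy-4-methylphenyl)-2-{(1R,3S,5R)-3-[(1E)-2,6-dimethylhepta-1,5-dien-1-yl]-5-methyl-2,8-dioxabicyclo[3.2.1]octan-1-yl}butane-1,2,3-triol F4. Ac2O/pyridine would acetylate the primary and secondary hydroxyls to give 24.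

Step 6. What may go wrong: enolisation of ketone 6 by the basic organometallic in place of addition, incomplete chelation control giving the C3' epimer, and racemisation of the α-hydroxy ketone before use. The fallback forms the C3'–C20' bond last, under Felkin–Anh control, which the same analysis predicts to give the same C3' configuration. It sets out from 5 and returns at 13. Silylation (TBSCl, imidazole) should give the silyl ether (2R)-2-[(tert-butyldimethylsilyl)oxy]-3-(2,5-dimethoxy-4-methylphenyl)-N-methoxy-N-methylpropanamide F5. Addition of 10 should give the acyl dihydrofuran (2R)-2-[(tert-butyldimethylsilyl)oxy]-3-(2,5-dimethoxy-4-methylphenyl)-1-[(5R)-5-ethenyl-5-methyl-4,5-dihydrofuran-2-yl]propan-1-one F6. Addition of BnOCH2Li anti to the non-chelating silyloxy group should give the tertiary alcohol (2S,3R)-1-(benzyloxy)-3-[(tert-butyldimethylsilyl)oxy]-4-(2,5-dimethoxy-4-methylphenyl)-2-[(5R)-5-ethenyl-5-methyl-4,5-dihydrofuran-2-yl]butan-2-ol F7. Bu4NF and then aqueous AcOH lead through 12 to 13.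

Step 7. What may go wrong: Markovnikov oxidation to the methyl ketone, oxypalladation of the alkene by the free hemiketal hydroxyl, and oxidation of the C2' carbinol. The fallback replaces the Wacker oxidation by hydroboration and alcohol oxidation on a masked ketal. It sets out from 13 and returns at 14. MeOH/PPTS should give the methyl ketal (2S,3R)-1-(benzyloxy)-4-(2,5-dimethoxy-4-methylphenyl)-2-[(5R)-5-ethenyl-2-methoxy-5-methyloxolan-2-yl]butane-2,3-diol F8. 9-BBN and then NaOH/H2O2 should give the primary alcohol (2S,3R)-1-(benzyloxy)-4-(2,5-dimethoxy-4-methylphenyl)-2-[(5R)-5-(2-hydroxyethyl)-2-methoxy-5-methyloxolan-2-yl]butane-2,3-diol F9. TEMPO/PhI(OAc)2, selective for the primary carbinol, should give the aldehyde (2S,3R)-1-(benzyloxy)-4-(2,5-dimethoxy-4-methylphenyl)-2-[(5R)-2-methoxy-5-methyl-5-(2-oxoethyl)oxolan-2-yl]butane-2,3-diol F10. Aqueous AcOH/THF would exchange methanol for the lactol bridge and give 14.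

Step 14. What may go wrong: acid-promoted ionisation of the allylic ether or ketal in the cerium medium, oxidation of the alkenes, and re-oxidation of the hydroquinone by air. The fallback moves the arene oxidation ahead of the tail and ends with a chemoselective phenol deacetylation. It sets out from 16 and returns at 26. (NH4)2Ce(NO3)6 should give the quinone triacetate (1S,5R)-1-[(2S,3R)-1,3-diacetoxy-2-hydroxy-4-(4-methyl-3,6-dioxocyclohexa-1,4-dien-1-yl)butan-2-yl]-5-methyl-2,8-dioxabicyclo[3.2.1]octan-3-yl acetate F11. Reductive acetylation (Zn, Ac2O, pyridine) should give the pentaacetate (1S,5R)-1-[(2S,3R)-1,3-diacetoxy-4-(2,5-diacetoxy-4-methylphenyl)-2-hydroxybutan-2-yl]-5-methyl-2,8-dioxabicyclo[3.2.1]octan-3-yl acetate F12. Coupling with 23 under the conditions of step 13 should give the tetraacetate [(2S,3R)-3-acetoxy-4-(2,5-diacetoxy-4-methylphenyl)-2-{(1R,3S,5R)-3-[(1E)-2,6-dimethylhepta-1,5-dien-1-yl]-5-methyl-2,8-dioxabicyclo[3.2.1]octan-1-yl}-2-hydroxybutyl] acetate F13. NH4OAc in aqueous MeOH would cleave only the two aryl acetates to give 26.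

## Further compounds

F1 | step 13 | 2-[(2S,3R)-4-(2,5-dimethoxy-4-methylphenyl)-1,2,3-trihydroxybutan-2-yl]-5-[(3E)-2-hydroxy-4,8-dimethylnona-3,7-dien-1-yl]-5-methyloxolan-2-ol, (5R), epimers at the carbinol and at C2 | OC[C@](O)([C@@H](Cc1cc(OC)c(C)cc1OC)O)C1(O)CC[C@](C)(CC(O)/C=C(\C)CCC=C(C)C)O1
F2 | step 13 | (3E)-1-{(2R)-5-[(2S,3R)-4-(2,5-dimethoxy-4-methylphenyl)-1,2,3-trihydroxybutan-2-yl]-5-hydroxy-2-methyloxolan-2-yl}-4,8-dimethylnona-3,7-dien-2-one | OC[C@](O)([C@@H](Cc1cc(OC)c(C)cc1OC)O)C1(O)CC[C@](C)(CC(=O)/C=C(\C)CCC=C(C)C)O1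
F3 | step 13 | 2-[(2S,3R)-4-(2,5-dimethoxy-4-methylphenyl)-1,2,3-trihydroxybutan-2-yl]-5-[(2S,3E)-2-hydroxy-4,8-dimethylnona-3,7-dien-1-yl]-5-methyloxolan-2-ol, (5R) | OC[C@](O)([C@@H](Cc1cc(OC)c(C)cc1OC)O)C1(O)CC[C@](C)(C[C@H](O)/C=C(\C)CCC=C(C)C)O1
F4 | step 13 | (2S,3R)-4-(2,5-dimethoxy-4-methylphenyl)-2-{(1R,3S,5R)-3-[(1E)-2,6-dimethylhepta-1,5-dien-1-yl]-5-methyl-2,8-dioxabicyclo[3.2.1]octan-1-yl}butane-1,2,3-triol | OC[C@](O)([C@@H](Cc1cc(OC)c(C)cc1OC)O)[C@]12CC[C@](C)(C[C@@H](/C=C(\C)CCC=C(C)C)O1)O2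
F5 | step 6 | (2R)-2-[(tert-butyldimethylsilyl)oxy]-3-(2,5-dimethoxy-4-methylphenyl)-N-methoxy-N-methylpropanamide | CON(C)C(=O)[C@@H](Cc1cc(OC)c(C)cc1OC)O[Si](C)(C)C(C)(C)C
F6 | step 6 | (2R)-2-[(tert-butyldimethylsilyl)oxy]-3-(2,5-dimethoxy-4-methylphenyl)-1-[(5R)-5-ethenyl-5-methyl-4,5-dihydrofuran-2-yl]propan-1-one | O=C(C1=CC[C@](C)(C=C)O1)[C@@H](Cc1cc(OC)c(C)cc1OC)O[Si](C)(C)C(C)(C)C
F7 | step 6 | (2S,3R)-1-(benzyloxy)-3-[(tert-butyldimethylsilyl)oxy]-4-(2,5-dimethoxy-4-methylphenyl)-2-[(5R)-5-ethenyl-5-methyl-4,5-dihydrofuran-2-yl]butan-2-ol | c1ccccc1COC[C@](O)([C@@H](Cc1cc(OC)c(C)cc1OC)O[Si](C)(C)C(C)(C)C)C1=CC[C@](C)(C=C)O1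
F8 | step 7 | (2S,3R)-1-(benzyloxy)-4-(2,5-dimethoxy-4-methylphenyl)-2-[(5R)-5-ethenyl-2-methoxy-5-methyloxolan-2-yl]butane-2,3-diol | c1ccccc1COC[C@](O)([C@@H](Cc1cc(OC)c(C)cc1OC)O)C1(OC)CC[C@](C)(C=C)O1
F9 | step 7 | (2S,3R)-1-(benzyloxy)-4-(2,5-dimethoxy-4-methylphenyl)-2-[(5R)-5-(2-hydroxyethyl)-2-methoxy-5-methyloxolan-2-yl]butane-2,3-diol | c1ccccc1COC[C@](O)([C@@H](Cc1cc(OC)c(C)cc1OC)O)C1(OC)CC[C@](C)(CCO)O1
F10 | step 7 | (2S,3R)-1-(benzyloxy)-4-(2,5-dimethoxy-4-methylphenyl)-2-[(5R)-2-methoxy-5-methyl-5-(2-oxoethyl)oxolan-2-yl]butane-2,3-diol | c1ccccc1COC[C@](O)([C@@H](Cc1cc(OC)c(C)cc1OC)O)C1(OC)CC[C@](C)(CC=O)O1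
F11 | step 14 | (1S,5R)-1-[(2S,3R)-1,3-diacetoxy-2-hydroxy-4-(4-methyl-3,6-dioxocyclohexa-1,4-dien-1-yl)butan-2-yl]-5-methyl-2,8-dioxabicyclo[3.2.1]octan-3-yl acetate | CC(=O)OC[C@](O)([C@@H](CC1=CC(=O)C(C)=CC1=O)OC(C)=O)[C@]12CC[C@](C)(CC(OC(C)=O)O1)O2
F12 | step 14 | (1S,5R)-1-[(2S,3R)-1,3-diacetoxy-4-(2,5-diacetoxy-4-methylphenyl)-2-hydroxybutan-2-yl]-5-methyl-2,8-dioxabicyclo[3.2.1]octan-3-yl acetate | CC(=O)OC[C@](O)([C@@H](Cc1cc(OC(C)=O)c(C)cc1OC(C)=O)OC(C)=O)[C@]12CC[C@](C)(CC(OC(C)=O)O1)O2
F13 | step 14 | [(2S,3R)-3-acetoxy-4-(2,5-diacetoxy-4-methylphenyl)-2-{(1R,3S,5R)-3-[(1E)-2,6-dimethylhepta-1,5-dien-1-yl]-5-methyl-2,8-dioxabicyclo[3.2.1]octan-1-yl}-2-hydroxybutyl] acetate | CC(=O)OC[C@](O)([C@@H](Cc1cc(OC(C)=O)c(C)cc1OC(C)=O)OC(C)=O)[C@]12CC[C@](C)(C[C@@H](/C=C(\C)CCC=C(C)C)O1)O2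
A1 | alternative 1 | (2R,3S,7R,9S,10E)-1-(2,5-dimethoxy-4-methylphenyl)-2,3,7,9-tetrahydroxy-3-(hydroxymethyl)-7,11,15-trimethylhexadeca-10,14-dien-4-one | OC[C@](O)([C@@H](Cc1cc(OC)c(C)cc1OC)O)C(=O)CC[C@@](C)(O)C[C@H](O)/C=C(\C)CCC=C(C)C
A2 | alternative 1 | (2R,3S,7R,10E)-1-(2,5-dimethoxy-4-methylphenyl)-2,3,7-trihydroxy-3-(hydroxymethyl)-7,11,15-trimethylhexadeca-10,14-diene-4,9-dione | OC[C@](O)([C@@H](Cc1cc(OC)c(C)cc1OC)O)C(=O)CC[C@@](C)(O)CC(=O)/C=C(\C)CCC=C(C)C
A3 | alternative 2 | (2R,3S,7R,9E)-1-(2,5-dimethoxy-4-methylphenyl)-2,3,7,11-tetrahydroxy-3-(hydroxymethyl)-7,11,15-trimethylhexadeca-9,14-dien-4-one, either configuration at C11 | OC[C@](O)([C@@H](Cc1cc(OC)c(C)cc1OC)O)C(=O)CC[C@@](C)(O)C/C=C/C(C)(O)CCC=C(C)C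
A4 | alternative 3 | [(2S,3R)-3-acetoxy-4-(2,5-dimethoxy-4-methylphenyl)-2-hydroxy-2-(5-methylfuran-2-yl)butyl] acetate | CC(=O)OC[C@](O)([C@@H](Cc1cc(OC)c(C)cc1OC)OC(C)=O)c1ccc(C)o1
A5 | alternative 3 | (1R,4R)-1-[(2S,3R)-1,3-diacetoxy-4-(2,5-dimethoxy-4-methylphenyl)-2-hydroxybutan-2-yl]-4-methyl-7-oxabicyclo[2.2.1]heptan-2-one | CC(=O)OC[C@](O)([C@@H](Cc1cc(OC)c(C)cc1OC)OC(C)=O)[C@]12CC[C@](C)(CC1=O)O2
A6 | alternative 3 | (1S,5R)-1-[(2S,3R)-1,3-diacetoxy-4-(2,5-dimethoxy-4-methylphenyl)-2-hydroxybutan-2-yl]-5-methyl-2,8-dioxabicyclo[3.2.1]octan-3-one | CC(=O)OC[C@](O)([C@@H](Cc1cc(OC)c(C)cc1OC)OC(C)=O)[C@]12CC[C@](C)(CC(=O)O1)O2
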